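**Assumption:** the target, 3,4-dimethoxy-5-methyl-6-[10-(methylsulfanyl)decyl]-2H-pyran-2-one (C19H32O4S), has no stereocentre and no stereogenic alkene. It is achiral, so no enantiocontrol is needed. The C2/C4 centres in intermediates 6 and 7 are labile and are erased when the ring forms.

## Retrosynthetic overview
1. Cleave the 4-O–CH3 bond. This leads back to the 4-hydroxy-2-pyrone 8, and the last step is a sulfide-safe, 4-O-selective methylation.
2. Open the lactone C2–O1 bond. This gives the acyclic 3,5-dioxo ester 7, and closing it with DBU forms the only ring.
3. Cleave C5–C6 of the pyrone (C4–C5 of 7). The fragments are the γ-carbanion of β-keto ester 6 (as its dianion) and the chain ester 3.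
4. Ester 3 comes from methyl 11-bromoundecanoate and NaSMe. Keto ester 6 comes from methyl methoxyacetate and propionyl chloride.

## Route

**Step 1**
Reactants: 1, methyl 11-bromoundecanoate; 2, sodium methanethiolate
Product: 3, methyl 11-(methylsulfanyl)undecanoate
Conditions: NaSMe (1.1 equiv), MeOH, 0 °C → rt, 3 h
Reagents that add atoms: sodium methanethiolate, [Na+].[S-]C
Why: This is an SN2 displacement of an unhindered primary bromide by a soft thiolate, and in MeOH any attack at the methyl ester is degenerate or reversible, so the ester survives.

**Step 2**
Reactants: 4, methyl methoxyacetate; 5, propionyl chloride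
Product: 6, methyl 2-methoxy-3-oxopentanoate (racemic, enolisable)
Conditions: 4 (2.0 equiv), LDA (2.05 equiv), THF, −78 °C, 30 min; then 5 (1.0 equiv), −78 °C, 1 h; AcOH/aq NH4Cl quench
Reagents that add atoms: propionyl chloride, CCC(=O)Cl
Why: This is a crossed Claisen-type C-acylation of a lithium ester enolate by an acid chloride, in which the second equivalent of enolate deprotonates the more acidic β-keto ester and so prevents double acylation.

**Step 3**
Reactants: 6, methyl 2-methoxy-3-oxopentanoate (2.0 equiv); 3, methyl 11-(methylsulfanyl)undecanoate (1.0 equiv)
Product: 7, methyl 2-methoxy-4-methyl-15-(methylsulfanyl)-3,5-dioxopentadecanoate (mixture of keto/enol forms and diastereomers, used crude)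
Conditions: 6, LDA (2.1 equiv per 6), THF, −78 → 0 °C; then 3, 0 °C → rt, 3 h; cold 1 M HCl quench
Reagents that add atoms: methyl 11-(methylsulfanyl)undecanoate, COC(=O)CCCCCCCCCCSC (acyl donor; loses MeOH)
Why: This is a Huckin–Weiler acylation of a β-keto ester dianion, which reacts only at the more basic γ-carbon (the CH2 of the ethyl group); the excess dianion deprotonates the triketide product, and the thioether is inert to LDA.

**Step 4**
Reactants: 7
Product: 8, 4-hydroxy-3-methoxy-5-methyl-6-[10-(methylsulfanyl)decyl]-2H-pyran-2-one
Conditions: DBU (2 equiv), toluene, rt → 60 °C, 4 h; 1 M HCl work-up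
Reagents that add atoms: none
Why: In this base-mediated enol lactonisation the C5 enolate oxygen attacks the C1 methyl ester and expels MeOH, and tautomerisation to the conjugated 4-hydroxy-2-pyrone drives the reaction and removes both labile stereocentres.

**Step 5**
Reactants: 8; 9, methanol
Product: 10, 3,4-dimethoxy-5-methyl-6-[10-(methylsulfanyl)decyl]-2H-pyran-2-one (target)
Conditions: MeOH (2 equiv), PPh3 (1.5 equiv), DIAD (1.5 equiv), THF, 0 °C → rt; chromatography removes any polar 2-methoxy-4-pyrone isomer
Reagents that add atoms: methanol, CO (only its CH3 is retained; the oxygen leaves as Ph3P=O)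
Why: In this Mitsunobu O-alkylation the acidic 4-OH (pKa about 5) is alkylated as its pyronate at O-4 to give the α-pyrone ether, and because no free MeI, Me2SO4 or MeOTf is present the dialkyl sulfide is not converted to a sulfonium salt.

## Compound list
| No. | Name | SMILES | Role |
|---|---|---|---|
| 1 | methyl 11-bromoundecanoate | COC(=O)CCCCCCCCCCBr | starting material |
| 2 | sodium methanethiolate | [Na+].[S-]C | starting material |
| 3 | methyl 11-(methylsulfanyl)undecanoate | COC(=O)CCCCCCCCCCSC | intermediate |
| 4 | methyl methoxyacetate | COCC(=O)OC | starting material |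
| 5 | propionyl chloride | CCC(=O)Cl | starting material |
| 6 | methyl 2-methoxy-3-oxopentanoate (racemic) | CCC(=O)C(OC)C(=O)OC | intermediate |
| 7 | methyl 2-methoxy-4-methyl-15-(methylsulfanyl)-3,5-dioxopentadecanoate (stereo/tautomer mixture) | COC(=O)C(OC)C(=O)C(C)C(=O)CCCCCCCCCCSC | intermediate |
| 8 | 4-hydroxy-3-methoxy-5-methyl-6-[10-(methylsulfanyl)decyl]-2H-pyran-2-one | COc1c(O)c(C)c(CCCCCCCCCCSC)oc1=O | intermediate |
| 9 | methanol | CO | starting material |
| 10 | 3,4-dimethoxy-5-methyl-6-[10-(methylsulfanyl)decyl]-2H-pyran-2-one | COc1c(C)c(CCCCCCCCCCSC)oc(=O)c1OC | target |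

## Summary
**Total steps:** 5.
**Longest linear sequence:** 4 steps (Step 1 or Step 2, then Steps 3, 4 and 5).

**Steps most likely to fail, with fallbacks**
1. **Step 3, dianion acylation.** The hindered secondary γ-carbanion may enolise ester 3 instead of adding to it, giving low conversion.
   - Fallback: replace acylation with an aldol/oxidation sequence.
   - Reduce 3 with DIBAL-H to 11-(methylsulfanyl)undecanal and add the dianion of 6 to it.
   - Oxidise the δ-hydroxy-β-keto ester to 7 with Dess–Martin periodinane, which tolerates the sulfide, then close the ring as in Step 4.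
2. **Step 5, methylation.** The competing outcome is O-2 alkylation, which gives the 2,3-dimethoxy-4-pyrone isomer. The sulfide also rules out forcing electrophilic methylation.
   - Fallback: introduce sulfur last.
   - Run Steps 3 and 4 with commercial methyl undec-10-enoate, then methylate the sulfide-free pyrone with Me2SO4/K2CO3 in acetone, the classical α-selective conditions.
   - Finish with a radical anti-Markovnikov thiol–ene addition of MeSH (AIBN, 70 °C) to the terminal alkene.
3. **Step 2, crossed Claisen.** The risks are self-condensation of the methoxyacetate enolate and O- or di-acylation.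
   - Fallback: form the C–OMe bond instead of the C–C bond.
   - Treat commercial methyl 3-oxopentanoate with p-ABSA/Et3N (Regitz diazo transfer), then carry out Rh2(OAc)4-catalysed O–H insertion into MeOH to give 6.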